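## Retrosynthetic overview

1. Target 24 ⇐ methacryloylation of the 8β-alcohol 22 ⇐ formate 21 (O8 stays masked through ring closure).
2. 21 ⇐ ring-closing metathesis at C1=C10 of the acyclic lactone 20; the ten-membered ring is formed last.
3. 20 ⇐ Mitsunobu inversion at C8 of 18 ⇐ key C7–C8 bond by intermolecular zinc Barbier carbonyl allylation of aldehyde 16 with bromobutenolide 12 (sets C7 and C8, unveils the α-methylene lactone).
4. 12 ⇐ ring-closing metathesis of the 2-(bromomethyl)acrylate of (S)-alcohol 8 (C6 from a Sharpless kinetic resolution); 16 ⇐ ozonolysis of methyl 2-allylacrylate 14.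
5. Ring order: five-membered lactone (step 7), then ten-membered carbocycle (step 12).

Assumption: positions are given in germacrane numbering (C6/C7 lactone carbons, C8 ester carbinol, C10 carries C14 = CO2Me, C4 carries C15 = CH3), and metal alkoxides or alkenylmetal species that are only protonated on work-up are not numbered.

## Route

Step 1
Reactants: 1 methyl but-2-ynoate; 2 but-3-en-1-ylmagnesium bromide
Product: 3 methyl (2E)-3-methylhepta-2,6-dienoate
Conditions: 2 (1.3 equiv), CuBr·SMe2 (1.3 equiv), THF, −78 °C; then 1, −78 °C, 1 h; H2O quench at −78 °C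
Reagents that add atoms: none
Why: Syn-carbocupration (conjugate addition of the organocopper to the ynoate) and cold protonation of the alkenylcopper with retention put the new chain trans to the ester, giving the E-trisubstituted alkene that becomes C4=C5.

Step 2
Reactants: 3 methyl (2E)-3-methylhepta-2,6-dienoate
Product: 4 (2E)-3-methylhepta-2,6-dien-1-ol
Conditions: iBu2AlH (2.5 equiv), CH2Cl2, −78 → 0 °C; aq. potassium sodium tartrate
Reagents that add atoms: none
Why: Aluminium hydride 1,2-reduction of the conjugated ester to the allylic alcohol leaves both alkenes and the E geometry untouched.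

Step 3
Reactants: 4 (2E)-3-methylhepta-2,6-dien-1-ol
Product: 5 (2E)-3-methylhepta-2,6-dienal
Conditions: MnO2 (15 equiv), CH2Cl2, rt
Reagents that add atoms: none
Why: Selective allylic alcohol oxidation under neutral conditions gives the enal without E/Z erosion or over-oxidation.

Step 4
Reactants: 5 (2E)-3-methylhepta-2,6-dienal; 6 ethenylmagnesium bromide
Product: 7 rac-(4E)-5-methylnona-1,4,8-trien-3-ol
Conditions: 6 (1.2 equiv), THF, −78 → 0 °C; then H2O
Reagents that add atoms: none
Why: Grignard 1,2-addition to the β,β-disubstituted enal gives the bis-allylic carbinol (future C6) as the racemate.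

Step 5
Reactants: 7 rac-(4E)-5-methylnona-1,4,8-trien-3-ol
Product: 8 (3S,4E)-5-methylnona-1,4,8-trien-3-ol
Conditions: Ti(OiPr)4 (0.2 equiv), D-(−)-diisopropyl tartrate (0.25 equiv), tBuOOH (0.6 equiv), 4 Å molecular sieves, CH2Cl2, −20 °C, to ca. 55–60% conversion
Reagents that add atoms: none
Why: Sharpless kinetic resolution (titanium/tartrate asymmetric epoxidation): with the D-(−)-tartrate the R enantiomer is epoxidised fast at its trisubstituted allylic alkene, so the mismatched S alcohol (future C6) is recovered in high ee.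

Step 6
Reactants: 8 (3S,4E)-5-methylnona-1,4,8-trien-3-ol; 9 2-(bromomethyl)prop-2-enoic acid
Product: 11 (3S,4E)-5-methylnona-1,4,8-trien-3-yl 2-(bromomethyl)prop-2-enoate, via O-acylisourea 10 (not isolated)
Conditions: DCC (1.3 equiv), DMAP (0.1 equiv), CH2Cl2, 0 °C
Reagents that add atoms: none
Why: Steglich esterification under neutral conditions acylates the oxygen without touching the C–O bond of the acid-sensitive bis-allylic carbinol, so the configuration is retained.

Step 7
Reactants: 11 (3S,4E)-5-methylnona-1,4,8-trien-3-yl 2-(bromomethyl)prop-2-enoate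
Product: 12 (5R)-3-(bromomethyl)-5-[(1E)-2-methylhexa-1,5-dien-1-yl]furan-2(5H)-one
Conditions: second-generation Grubbs catalyst (H2IMes)(PCy3)Cl2Ru=CHPh (5 mol%), CH2Cl2 (5 mM), 40 °C
Reagents that add atoms: none
Why: Ring-closing metathesis between the carbinol vinyl group and the acrylate closes the five-membered lactone quickly, whereas any closure involving the distal vinyl group would need an E-alkene inside a seven- or nine-membered ring.

Step 8
Reactants: 13 methyl 2-(bromomethyl)prop-2-enoate; 6 ethenylmagnesium bromide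
Product: 14 methyl 2-methylidenepent-4-enoate
Conditions: 6 (1.1 equiv), CuI (5 mol%), THF, −78 → −20 °C
Reagents that add atoms: none
Why: Copper-catalysed allylic substitution of the bromide by the vinyl Grignard reagent (direct and allyl-transposed attack give the same product) is faster than addition to the ester at low temperature.

Step 9
Reactants: 14 methyl 2-methylidenepent-4-enoate
Product: 16 methyl 2-methylidene-4-oxobutanoate, via secondary ozonide 15 (not isolated)
Conditions: O3 (1.0 equiv), CH2Cl2, −78 °C; then Me2S, −78 °C → rt; solution used at once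
Reagents that add atoms: ozone, O=[O+][O-]
Why: Ozonolysis with reductive work-up: electrophilic ozone attacks the electron-rich monosubstituted alkene far faster than the acrylate, and the neutral work-up avoids isomerising the β,γ-unsaturated aldehyde.

Step 10
Reactants: 12 (5R)-3-(bromomethyl)-5-[(1E)-2-methylhexa-1,5-dien-1-yl]furan-2(5H)-one; 16 methyl 2-methylidene-4-oxobutanoate
Product: 18 methyl (4S)-4-hydroxy-2-methylidene-4-[(2R,3R)-2-[(1E)-2-methylhexa-1,5-dien-1-yl]-4-methylidene-5-oxooxolan-3-yl]butanoate, via allylzinc bromide 17 (not isolated)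
Conditions: Zn dust (3 equiv), 16 (2 equiv), THF/sat. aq. NH4Cl (2:1), 0 °C → rt
Reagents that add atoms: none
Why: Barbier-type carbonyl allylation: zinc inserts into the allylic C–Br bond and the allylzinc adds through its γ-carbon (C7) in a closed chair transition state, on the lactone face anti to the C6 alkenyl group (7R, trans to C6) and with the aldehyde chain equatorial (anti adduct, 8S), which also unveils the α-methylene lactone.

Step 11
Reactants: 18 methyl (4S)-4-hydroxy-2-methylidene-4-[(2R,3R)-2-[(1E)-2-methylhexa-1,5-dien-1-yl]-4-methylidene-5-oxooxolan-3-yl]butanoate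
Product: 20 methyl (4R)-4-(formyloxy)-2-methylidene-4-[(2R,3R)-2-[(1E)-2-methylhexa-1,5-dien-1-yl]-4-methylidene-5-oxooxolan-3-yl]butanoate, via alkoxyphosphonium formate 19 (not isolated)
Conditions: PPh3 (2 equiv), DIAD (2 equiv), HCO2H (3 equiv), THF, 0 °C → rt
Reagents that add atoms: formic acid, O=CO
Why: Mitsunobu reaction: formate displaces the alkoxyphosphonium by SN2 with inversion (8S to 8R, the 8β-oxygen of the target), and the small formate masks O8 against lactonisation onto the C14 ester and brings no alkene into the metathesis.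

Step 12
Reactants: 20 methyl (4R)-4-(formyloxy)-2-methylidene-4-[(2R,3R)-2-[(1E)-2-methylhexa-1,5-dien-1-yl]-4-methylidene-5-oxooxolan-3-yl]butanoate
Product: 21 methyl (3aR,4R,6E,10E,11aR)-4-(formyloxy)-10-methyl-3-methylidene-2-oxo-2,3,3a,4,5,8,9,11a-octahydrocyclodeca[b]furan-6-carboxylate
Conditions: second-generation Hoveyda–Grubbs catalyst (H2IMes)Cl2Ru(=CH-C6H4-2-OiPr) (15 mol%, in portions), toluene (1 mM), 80 °C
Reagents that add atoms: none
Why: Ring-closing metathesis: the ruthenium alkylidene formed at the terminal vinyl group closes onto the 2-substituted acrylate with loss of ethene, the ten-membered ring that already holds the 4E alkene forming the ring-cis C1=C10 bond (CO2Me trans to C2), while closure onto the lactone methylidene would need an E-alkene in an eight-membered ring.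

Step 13
Reactants: 21 methyl (3aR,4R,6E,10E,11aR)-4-(formyloxy)-10-methyl-3-methylidene-2-oxo-2,3,3a,4,5,8,9,11a-octahydrocyclodeca[b]furan-6-carboxylate
Product: 22 methyl (3aR,4R,6E,10E,11aR)-4-hydroxy-10-methyl-3-methylidene-2-oxo-2,3,3a,4,5,8,9,11a-octahydrocyclodeca[b]furan-6-carboxylate
Conditions: KHCO3 (0.3 equiv), MeOH, 0 °C, monitored and quenched with pH 7 buffer
Reagents that add atoms: none
Why: Base-catalysed transesterification (methanolysis): the formate is far more electrophilic than the methyl ester, the lactone or the conjugated esters, so it alone is cleaved at 0 °C and no stereocentre is touched.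

Step 14
Reactants: 22 methyl (3aR,4R,6E,10E,11aR)-4-hydroxy-10-methyl-3-methylidene-2-oxo-2,3,3a,4,5,8,9,11a-octahydrocyclodeca[b]furan-6-carboxylate; 23 2-methylprop-2-enoic anhydride
Product: 24 methyl (3aR,4R,6E,10E,11aR)-10-methyl-3-methylidene-4-[(2-methylprop-2-enoyl)oxy]-2-oxo-2,3,3a,4,5,8,9,11a-octahydrocyclodeca[b]furan-6-carboxylate (CNP0317149.1)
Conditions: 23 (3 equiv), Et3N, DMAP (0.2 equiv), CH2Cl2, 0 °C → rt
Reagents that add atoms: none
Why: DMAP-catalysed acylation (nucleophilic catalysis) of the secondary 8β-alcohol reacts only at the O–H bond, so C8 keeps its configuration.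

## Compound list

1 | methyl but-2-ynoate | CC#CC(=O)OC | starting material
2 | but-3-en-1-ylmagnesium bromide | C=CCC[Mg]Br | starting material
3 | methyl (2E)-3-methylhepta-2,6-dienoate | C=CCC/C(C)=C/C(=O)OC | intermediate
4 | (2E)-3-methylhepta-2,6-dien-1-ol | C=CCC/C(C)=C/CO | intermediate
5 | (2E)-3-methylhepta-2,6-dienal | C=CCC/C(C)=C/C=O | intermediate
6 | ethenylmagnesium bromide | C=C[Mg]Br | starting material
7 | rac-(4E)-5-methylnona-1,4,8-trien-3-ol | C=CC(O)/C=C(C)/CCC=C | intermediate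
8 | (3S,4E)-5-methylnona-1,4,8-trien-3-ol | C=C[C@H](O)/C=C(C)/CCC=C | intermediate
9 | 2-(bromomethyl)prop-2-enoic acid | C=C(CBr)C(=O)O | starting material
10 | O-[2-(bromomethyl)prop-2-enoyl]-N,N'-dicyclohexylisourea | C=C(CBr)C(=O)OC(=NC1CCCCC1)NC1CCCCC1 | intermediate (not isolated)
11 | (3S,4E)-5-methylnona-1,4,8-trien-3-yl 2-(bromomethyl)prop-2-enoate | C=C[C@H](OC(=O)C(=C)CBr)/C=C(C)/CCC=C | intermediate
12 | (5R)-3-(bromomethyl)-5-[(1E)-2-methylhexa-1,5-dien-1-yl]furan-2(5H)-one | BrCC1=C[C@@H](/C=C(C)/CCC=C)OC1=O | intermediate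
13 | methyl 2-(bromomethyl)prop-2-enoate | C=C(CBr)C(=O)OC | starting material
14 | methyl 2-methylidenepent-4-enoate | C=CCC(=C)C(=O)OC | intermediate
15 | methyl 2-(1,2,4-trioxolan-3-ylmethyl)prop-2-enoate (secondary ozonide) | C=C(CC1OCOO1)C(=O)OC | intermediate (not isolated)
16 | methyl 2-methylidene-4-oxobutanoate | C=C(CC=O)C(=O)OC | intermediate
17 | bromo{[(5R)-5-[(1E)-2-methylhexa-1,5-dien-1-yl]-2-oxo-2,5-dihydrofuran-3-yl]methyl}zinc | Br[Zn]CC1=C[C@@H](/C=C(C)/CCC=C)OC1=O | intermediate (not isolated)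
18 | methyl (4S)-4-hydroxy-2-methylidene-4-[(2R,3R)-2-[(1E)-2-methylhexa-1,5-dien-1-yl]-4-methylidene-5-oxooxolan-3-yl]butanoate | O[C@H]([C@@H]1[C@@H](/C=C(C)/CCC=C)OC(=O)C1=C)CC(=C)C(=O)OC | intermediate
19 | alkoxytriphenylphosphonium formate of 18 (P–O bond at C8, 8S retained) | c1ccccc1[P+](c1ccccc1)(c1ccccc1)O[C@H]([C@@H]1[C@@H](/C=C(C)/CCC=C)OC(=O)C1=C)CC(=C)C(=O)OC.[O-]C=O | intermediate (not isolated)
20 | methyl (4R)-4-(formyloxy)-2-methylidene-4-[(2R,3R)-2-[(1E)-2-methylhexa-1,5-dien-1-yl]-4-methylidene-5-oxooxolan-3-yl]butanoate | O=CO[C@@H]([C@@H]1[C@@H](/C=C(C)/CCC=C)OC(=O)C1=C)CC(=C)C(=O)OC | intermediate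
21 | methyl (3aR,4R,6E,10E,11aR)-4-(formyloxy)-10-methyl-3-methylidene-2-oxo-2,3,3a,4,5,8,9,11a-octahydrocyclodeca[b]furan-6-carboxylate | O=CO[C@@H]1C/C(C(=O)OC)=C\CC/C(C)=C/[C@H]2OC(=O)C(=C)[C@@H]21 | intermediate
22 | methyl (3aR,4R,6E,10E,11aR)-4-hydroxy-10-methyl-3-methylidene-2-oxo-2,3,3a,4,5,8,9,11a-octahydrocyclodeca[b]furan-6-carboxylate | O[C@@H]1C/C(C(=O)OC)=C\CC/C(C)=C/[C@H]2OC(=O)C(=C)[C@@H]21 | intermediate
23 | 2-methylprop-2-enoic anhydride | C=C(C)C(=O)OC(=O)C(C)=C | starting material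
24 | methyl (3aR,4R,6E,10E,11aR)-10-methyl-3-methylidene-4-[(2-methylprop-2-enoyl)oxy]-2-oxo-2,3,3a,4,5,8,9,11a-octahydrocyclodeca[b]furan-6-carboxylate | C=C(C)C(=O)O[C@@H]1C/C(C(=O)OC)=C\CC/C(C)=C/[C@H]2OC(=O)C(=C)[C@@H]21 | target

## Step count and weak points

Total steps: 14. Longest linear sequence: 12 (steps 1–7, then 10–14); steps 8–9 run in parallel.

The three steps most likely to fail, each with a fallback:

Step 12 (closing the ten-membered ring onto an electron-poor 1,1-disubstituted olefin; oligomers or no turnover are the likely failures). The fallback carries C14 through the ring closure as an electron-neutral allylic silyl ether and oxidises it to the ester afterwards. It sets out from 16 and comes back at 21. Aldehyde 16 is converted with HC(OMe)3 and PPTS in MeOH into methyl 4,4-dimethoxy-2-methylidenebutanoate F1, reduced with iBu2AlH to 4,4-dimethoxy-2-methylidenebutan-1-ol F2, silylated with TBSCl and imidazole to tert-butyl[(4,4-dimethoxy-2-methylidenebutyl)oxy]dimethylsilane F3, and unmasked with PPTS in wet acetone to 3-({[tert-butyl(dimethyl)silyl]oxy}methyl)but-3-enal F4. Zinc-mediated coupling of F4 with 12 under the conditions of step 10 gives (4R,5R)-4-[(1S)-3-({[tert-butyl(dimethyl)silyl]oxy}methyl)-1-hydroxybut-3-en-1-yl]-5-[(1E)-2-methylhexa-1,5-dien-1-yl]-3-methylideneoxolan-2-one F5. Mitsunobu formylation as in step 11 gives (1R)-3-({[tert-butyl(dimethyl)silyl]oxy}methyl)-1-[(2R,3R)-2-[(1E)-2-methylhexa-1,5-dien-1-yl]-4-methylidene-5-oxooxolan-3-yl]but-3-en-1-yl formate F6. Metathesis (second-generation Grubbs catalyst, toluene, 80 °C, 1 mM) gives (3aR,4R,6E,10E,11aR)-6-({[tert-butyl(dimethyl)silyl]oxy}methyl)-10-methyl-3-methylidene-2-oxo-2,3,3a,4,5,8,9,11a-octahydrocyclodeca[b]furan-4-yl formate F7. HF·pyridine then frees (3aR,4R,6E,10E,11aR)-6-(hydroxymethyl)-10-methyl-3-methylidene-2-oxo-2,3,3a,4,5,8,9,11a-octahydrocyclodeca[b]furan-4-yl formate F8, MnO2 gives (3aR,4R,6E,10E,11aR)-6-formyl-10-methyl-3-methylidene-2-oxo-2,3,3a,4,5,8,9,11a-octahydrocyclodeca[b]furan-4-yl formate F9, NaClO2/NaH2PO4/2-methylbut-2-ene gives (3aR,4R,6E,10E,11aR)-4-(formyloxy)-10-methyl-3-methylidene-2-oxo-2,3,3a,4,5,8,9,11a-octahydrocyclodeca[b]furan-6-carboxylic acid F10, and MeI with K2CO3 in DMF returns 21.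

Step 10 (aldehyde 16 can slip into conjugation, and the anti/syn ratio at C8 in aqueous zinc chemistry may be modest). The fallback replaces the Barbier reaction by an allylboration; it sets out from 12 and comes back at 18. Bromide 12 is borylated (B2pin2, Pd2(dba)3 as source of zerovalent palladium, toluene, 50 °C) to 2-{[(5R)-5-[(1E)-2-methylhexa-1,5-dien-1-yl]-2-oxo-2,5-dihydrofuran-3-yl]methyl}-4,4,5,5-tetramethyl-1,3,2-dioxaborolane F11. F11 adds to 16 in dry toluene (rt to 50 °C, or Sc(OTf)3 catalysis at −78 °C) through a tight boron-centred chair transition state with the same anti sense, and work-up with triethanolamine gives 18.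

Step 11 (elimination or sluggish SN2 at the β-branched carbinol). The fallback inverts C8 by oxidation and reduction instead of substitution; it sets out from 18 and comes back at 20. Dess–Martin periodinane buffered with NaHCO3 gives methyl 2-methylidene-4-[(2R,3S)-2-[(1E)-2-methylhexa-1,5-dien-1-yl]-4-methylidene-5-oxooxolan-3-yl]-4-oxobutanoate F12, which is reduced at once because it can isomerise. Reagent-controlled reduction with (S)-Me-CBS oxazaborolidine and catecholborane (toluene, −78 °C, the branched C7 side acting as the large group) gives methyl (4R)-4-hydroxy-2-methylidene-4-[(2R,3R)-2-[(1E)-2-methylhexa-1,5-dien-1-yl]-4-methylidene-5-oxooxolan-3-yl]butanoate F13, and acetic formic anhydride with pyridine gives 20.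

Further compounds

F1 | step 12 | methyl 4,4-dimethoxy-2-methylidenebutanoate | COC(OC)CC(=C)C(=O)OC
F2 | step 12 | 4,4-dimethoxy-2-methylidenebutan-1-ol | COC(OC)CC(=C)CO
F3 | step 12 | tert-butyl[(4,4-dimethoxy-2-methylidenebutyl)oxy]dimethylsilane | COC(OC)CC(=C)CO[Si](C)(C)C(C)(C)C
F4 | step 12 | 3-({[tert-butyl(dimethyl)silyl]oxy}methyl)but-3-enal | O=CCC(=C)CO[Si](C)(C)C(C)(C)C
F5 | step 12 | (4R,5R)-4-[(1S)-3-({[tert-butyl(dimethyl)silyl]oxy}methyl)-1-hydroxybut-3-en-1-yl]-5-[(1E)-2-methylhexa-1,5-dien-1-yl]-3-methylideneoxolan-2-one | O[C@H]([C@@H]1[C@@H](/C=C(C)/CCC=C)OC(=O)C1=C)CC(=C)CO[Si](C)(C)C(C)(C)C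
F6 | step 12 | (1R)-3-({[tert-butyl(dimethyl)silyl]oxy}methyl)-1-[(2R,3R)-2-[(1E)-2-methylhexa-1,5-dien-1-yl]-4-methylidene-5-oxooxolan-3-yl]but-3-en-1-yl formate | O=CO[C@@H]([C@@H]1[C@@H](/C=C(C)/CCC=C)OC(=O)C1=C)CC(=C)CO[Si](C)(C)C(C)(C)C
F7 | step 12 | (3aR,4R,6E,10E,11aR)-6-({[tert-butyl(dimethyl)silyl]oxy}methyl)-10-methyl-3-methylidene-2-oxo-2,3,3a,4,5,8,9,11a-octahydrocyclodeca[b]furan-4-yl formate | O=CO[C@@H]1C/C(CO[Si](C)(C)C(C)(C)C)=C\CC/C(C)=C/[C@H]2OC(=O)C(=C)[C@@H]21
F8 | step 12 | (3aR,4R,6E,10E,11aR)-6-(hydroxymethyl)-10-methyl-3-methylidene-2-oxo-2,3,3a,4,5,8,9,11a-octahydrocyclodeca[b]furan-4-yl formate | O=CO[C@@H]1C/C(CO)=C\CC/C(C)=C/[C@H]2OC(=O)C(=C)[C@@H]21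
F9 | step 12 | (3aR,4R,6E,10E,11aR)-6-formyl-10-methyl-3-methylidene-2-oxo-2,3,3a,4,5,8,9,11a-octahydrocyclodeca[b]furan-4-yl formate | O=CO[C@@H]1C/C(C=O)=C\CC/C(C)=C/[C@H]2OC(=O)C(=C)[C@@H]21
F10 | step 12 | (3aR,4R,6E,10E,11aR)-4-(formyloxy)-10-methyl-3-methylidene-2-oxo-2,3,3a,4,5,8,9,11a-octahydrocyclodeca[b]furan-6-carboxylic acid | O=CO[C@@H]1C/C(C(=O)O)=C\CC/C(C)=C/[C@H]2OC(=O)C(=C)[C@@H]21
F11 | step 10 | 2-{[(5R)-5-[(1E)-2-methylhexa-1,5-dien-1-yl]-2-oxo-2,5-dihydrofuran-3-yl]methyl}-4,4,5,5-tetramethyl-1,3,2-dioxaborolane | CC1(C)OB(CC2=C[C@@H](/C=C(C)/CCC=C)OC2=O)OC1(C)C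
F12 | step 11 | methyl 2-methylidene-4-[(2R,3S)-2-[(1E)-2-methylhexa-1,5-dien-1-yl]-4-methylidene-5-oxooxolan-3-yl]-4-oxobutanoate | O=C(CC(=C)C(=O)OC)[C@@H]1[C@@H](/C=C(C)/CCC=C)OC(=O)C1=C
F13 | step 11 | methyl (4R)-4-hydroxy-2-methylidene-4-[(2R,3R)-2-[(1E)-2-methylhexa-1,5-dien-1-yl]-4-methylidene-5-oxooxolan-3-yl]butanoate | O[C@@H]([C@@H]1[C@@H](/C=C(C)/CCC=C)OC(=O)C1=C)CC(=C)C(=O)OC
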